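**Strategy.** Everything rests on opening the pyran ring (ring C) of the upper flavan unit at O1–C2 and C4a–C4. The benzylic carbons C2 and C4 are 1,3-related, so C2–C3–C4 is a chalcone (carbonyl = C2, β-carbon = C4, already bonded to C8 of benzyl-protected (+)-catechin) and O1–C8a–C4a of ring A is an ortho-borylated phenol. A rhodium/chiral diene conjugate arylation with in situ cycloketalization and dehydration joins them in one operation, forms both ring bonds and sets C4 under catalyst control. One hydrogenation then adds hydrogen anti to the C4 aryl group (C2, 2,4-cis) and frees all phenols.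

Key step: step 7

Remark: the target is read as (2S,4S)-2,4-cis in the upper unit and (2R,3S) in the (+)-catechin unit. Atoms of the catechin unit are marked (cat). 3',4'-Bis(benzyloxy)acetophenone, 4-bromoresorcinol and bis(pinacolato)diboron are taken as commercial.

**Step 1**
Reactants: 1 (+)-catechin; 2 benzyl bromide
Product: 3 (2R,3S)-5,7-bis(benzyloxy)-2-[3,4-bis(benzyloxy)phenyl]chroman-3-ol
Conditions: BnBr (4.4 equiv), K2CO3 (4.5 equiv), DMF, 0 °C → rt
Reagents that add atoms: benzyl bromide, BrCc1ccccc1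
Why: Williamson etherification; K2CO3 deprotonates only the four phenols, so the secondary C3 alcohol stays free and no stereocenter is touched.

**Step 2**
Reactants: 3; 4 N-bromosuccinimide
Product: 5 (2R,3S)-5,7-bis(benzyloxy)-2-[3,4-bis(benzyloxy)phenyl]-8-bromochroman-3-ol
Conditions: NBS (1.05 equiv), CH2Cl2, −78 °C → rt
Reagents that add atoms: N-bromosuccinimide, BrN1C(=O)CCC1=O
Why: Electrophilic aromatic bromination of the phloroglucinol-type ring of the catechin unit, for which C8(cat) is the established preferred site in this tetrabenzyl ether; the catechol diether ring is far less activated.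

**Step 3**
Reactants: 5; 6 N,N-dimethylformamide
Product: 8 (2R,3S)-5,7-bis(benzyloxy)-2-[3,4-bis(benzyloxy)phenyl]-3-hydroxychroman-8-carbaldehyde, via aryllithium alkoxide 7 (not isolated)
Conditions: n-BuLi (2.2 equiv), THF, −78 °C; DMF (5 equiv), −78 → 0 °C; sat. aq. NH4Cl
Reagents that add atoms: N,N-dimethylformamide, CN(C)C=O
Why: The first equivalent of n-BuLi deprotonates the C3 alcohol, the second effects bromine–lithium exchange, and the aryllithium is formylated by DMF (Bouveault aldehyde synthesis); existing stereocenters are not involved.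

**Step 4**
Reactants: 8; 9 3',4'-bis(benzyloxy)acetophenone
Product: 11 (E)-1-[3,4-bis(benzyloxy)phenyl]-3-{(2R,3S)-5,7-bis(benzyloxy)-2-[3,4-bis(benzyloxy)phenyl]-3-hydroxychroman-8-yl}prop-2-en-1-one, via aldol adduct 10 (not isolated)
Conditions: KOH (aq.), EtOH/THF, rt → 40 °C
Reagents that add atoms: none
Why: Claisen–Schmidt aldol condensation of a non-enolisable aldehyde with the acetophenone enolate; E1cB dehydration should give the thermodynamically favoured E-enone.

**Step 5**
Reactants: 12 4-bromoresorcinol; 2 benzyl bromide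
Product: 13 5-(benzyloxy)-2-bromophenol
Conditions: BnBr (1.0 equiv), K2CO3 (1.0 equiv), acetone, 0 °C → rt
Reagents that add atoms: benzyl bromide, BrCc1ccccc1
Why: Williamson mono-etherification; the hydroxyl remote from bromine is the less hindered and its phenoxide the more nucleophilic, so it should be benzylated preferentially, with the regioisomer and bis-ether removed by chromatography.

**Step 6**
Reactants: 13; 14 bis(pinacolato)diboron
Product: 15 5-(benzyloxy)-2-(4,4,5,5-tetramethyl-1,3,2-dioxaborolan-2-yl)phenol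
Conditions: B2pin2 (1.3 equiv), PdCl2(dppf)·CH2Cl2 (5 mol %), KOAc (3 equiv), 1,4-dioxane, 90 °C
Reagents that add atoms: bis(pinacolato)diboron, CC1(C)OB(OC1(C)C)B1OC(C)(C)C(C)(C)O1
Why: Miyaura borylation of the aryl bromide; the weak base KOAc tolerates the free ortho phenol and the pinacol ester is the storable form of this electron-rich boron reagent.

**Step 7**
Reactants: 11; 15
Product: 18 (2R,3S)-5,7-bis(benzyloxy)-8-{(4S)-7-(benzyloxy)-2-[3,4-bis(benzyloxy)phenyl]-4H-chromen-4-yl}-2-[3,4-bis(benzyloxy)phenyl]chroman-3-ol, via keto-phenol adduct 16 (not isolated), via cyclic hemiketal 17 (not isolated)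
Conditions: 15 (2.5 equiv), [RhCl(C2H4)2]2 (3 mol %), (R,R)-Ph-bod* [(1R,4R)-2,5-diphenylbicyclo[2.2.2]octa-2,5-diene] (6.6 mol %), KOH (0.5 equiv), 1,4-dioxane/H2O 10:1, 50 °C; then PPTS (10 mol %), 4 Å MS, toluene, 50 °C, argon
Reagents that add atoms: none
Why: Hayashi–Miyaura asymmetric 1,4-addition followed by cycloketalization: the boronate transmetalates to a hydroxo–rhodium diene complex, the aryl–rhodium bond adds across the (E)-enone with the aryl carbon (future C4a) going to the β-carbon (C4), and water protonates the oxa-π-allyl rhodium to give keto-phenol 16. The closest known reaction type is the rhodium/chiral diene conjugate arylation of chalcones with ortho-hydroxyarylboron reagents that ends in a 4H-chromene. Ring C closes by 6-exo-trig attack of the ortho phenol oxygen O1 on the C2 carbonyl (hemiketal 17), and PPTS then removes water across C2–C3. C4 is the only new stereocenter and is set by the chiral diene on rhodium, whose antipode is chosen so that the aryl group arrives on the Re face of C4 (C8(cat) > C3 > H), the (R,R) ligand on the usual quadrant model for E-enones and its enantiomer should the sense prove opposite; the remote catechin stereocenters should exert little bias. The step needs 1,4- over 1,2-addition (inherent to aryl–rhodium), a fixed sense of annulation (secured by the C–B bond ortho to the free hydroxyl and by the carbonyl sitting at C2) and open enone faces (the di-ortho-oxygenated catechin ring lies in the enone plane, so its ortho groups do not cover C4). The excess of 15 offsets protodeboronation of this electron-rich boronate.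

**Step 8**
Reactants: 18
Product: 19 (2R,3S)-2-(3,4-dihydroxyphenyl)-8-[(2S,4S)-2-(3,4-dihydroxyphenyl)-7-hydroxychroman-4-yl]chroman-3,5,7-triol
Conditions: H2 (4 bar), Pd(OH)2/C (20 wt %), THF/MeOH 1:1, rt, degassed
Reagents that add atoms: none
Why: Heterogeneous hydrogenation; the bulky catechin aryl group at C4 shields one face of the enol ether, so hydrogen should add to C2=C3 anti to it and place the C2 aryl group cis to the C4 aryl group (2S), while the same catalyst hydrogenolyses the seven benzyl ethers and leaves the flavan C2–O bonds intact, as is usual for benzylated flavan-3-ols.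

**Compound list**
1 | (+)-catechin | Oc1cc(O)c2c(c1)O[C@H](c1ccc(O)c(O)c1)[C@@H](O)C2 | starting material
2 | benzyl bromide | BrCc1ccccc1 | starting material
3 | (2R,3S)-5,7-bis(benzyloxy)-2-[3,4-bis(benzyloxy)phenyl]chroman-3-ol | c1c(OCc3ccccc3)cc(OCc3ccccc3)c2c1O[C@H](c1ccc(OCc3ccccc3)c(OCc3ccccc3)c1)[C@@H](O)C2 | intermediate
4 | N-bromosuccinimide | BrN1C(=O)CCC1=O | starting material
5 | (2R,3S)-5,7-bis(benzyloxy)-2-[3,4-bis(benzyloxy)phenyl]-8-bromochroman-3-ol | Brc1c(OCc3ccccc3)cc(OCc3ccccc3)c2c1O[C@H](c1ccc(OCc3ccccc3)c(OCc3ccccc3)c1)[C@@H](O)C2 | intermediate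
6 | N,N-dimethylformamide | CN(C)C=O | starting material
7 | [(2R,3S)-5,7-bis(benzyloxy)-2-[3,4-bis(benzyloxy)phenyl]-3-(lithiooxy)chroman-8-yl]lithium | [Li]c1c(OCc3ccccc3)cc(OCc3ccccc3)c2c1O[C@H](c1ccc(OCc3ccccc3)c(OCc3ccccc3)c1)[C@@H](O[Li])C2 | intermediate
8 | (2R,3S)-5,7-bis(benzyloxy)-2-[3,4-bis(benzyloxy)phenyl]-3-hydroxychroman-8-carbaldehyde | O=Cc1c(OCc3ccccc3)cc(OCc3ccccc3)c2c1O[C@H](c1ccc(OCc3ccccc3)c(OCc3ccccc3)c1)[C@@H](O)C2 | intermediate
9 | 3',4'-bis(benzyloxy)acetophenone | CC(=O)c1ccc(OCc2ccccc2)c(OCc2ccccc2)c1 | starting material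
10 | 1-[3,4-bis(benzyloxy)phenyl]-3-{(2R,3S)-5,7-bis(benzyloxy)-2-[3,4-bis(benzyloxy)phenyl]-3-hydroxychroman-8-yl}-3-hydroxypropan-1-one (carbinol epimers) | O=C(CC(O)c1c(OCc3ccccc3)cc(OCc3ccccc3)c2c1O[C@H](c1ccc(OCc3ccccc3)c(OCc3ccccc3)c1)[C@@H](O)C2)c1ccc(OCc2ccccc2)c(OCc2ccccc2)c1 | intermediate
11 | (E)-1-[3,4-bis(benzyloxy)phenyl]-3-{(2R,3S)-5,7-bis(benzyloxy)-2-[3,4-bis(benzyloxy)phenyl]-3-hydroxychroman-8-yl}prop-2-en-1-one | O=C(/C=C/c1c(OCc3ccccc3)cc(OCc3ccccc3)c2c1O[C@H](c1ccc(OCc3ccccc3)c(OCc3ccccc3)c1)[C@@H](O)C2)c1ccc(OCc2ccccc2)c(OCc2ccccc2)c1 | intermediate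
12 | 4-bromoresorcinol (4-bromobenzene-1,3-diol) | Oc1ccc(Br)c(O)c1 | starting material
13 | 5-(benzyloxy)-2-bromophenol | Oc1cc(OCc2ccccc2)ccc1Br | intermediate
14 | bis(pinacolato)diboron | CC1(C)OB(OC1(C)C)B1OC(C)(C)C(C)(C)O1 | starting material
15 | 5-(benzyloxy)-2-(4,4,5,5-tetramethyl-1,3,2-dioxaborolan-2-yl)phenol | Oc1cc(OCc2ccccc2)ccc1B1OC(C)(C)C(C)(C)O1 | intermediate
16 | (3S)-3-[4-(benzyloxy)-2-hydroxyphenyl]-1-[3,4-bis(benzyloxy)phenyl]-3-{(2R,3S)-5,7-bis(benzyloxy)-2-[3,4-bis(benzyloxy)phenyl]-3-hydroxychroman-8-yl}propan-1-one | O=C(C[C@@H](c1ccc(OCc3ccccc3)cc1O)c1c(OCc3ccccc3)cc(OCc3ccccc3)c2c1O[C@H](c1ccc(OCc3ccccc3)c(OCc3ccccc3)c1)[C@@H](O)C2)c1ccc(OCc2ccccc2)c(OCc2ccccc2)c1 | intermediate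
17 | (4S)-7-(benzyloxy)-2-[3,4-bis(benzyloxy)phenyl]-4-{(2R,3S)-5,7-bis(benzyloxy)-2-[3,4-bis(benzyloxy)phenyl]-3-hydroxychroman-8-yl}chroman-2-ol (C2 epimers) | O(Cc3ccccc3)c1ccc2c(c1)OC(O)(c1ccc(OCc3ccccc3)c(OCc3ccccc3)c1)C[C@@H]2c1c(OCc3ccccc3)cc(OCc3ccccc3)c2c1O[C@H](c1ccc(OCc3ccccc3)c(OCc3ccccc3)c1)[C@@H](O)C2 | intermediate
18 | (2R,3S)-5,7-bis(benzyloxy)-8-{(4S)-7-(benzyloxy)-2-[3,4-bis(benzyloxy)phenyl]-4H-chromen-4-yl}-2-[3,4-bis(benzyloxy)phenyl]chroman-3-ol | O(Cc3ccccc3)c1ccc2c(c1)OC(c1ccc(OCc3ccccc3)c(OCc3ccccc3)c1)=C[C@@H]2c1c(OCc3ccccc3)cc(OCc3ccccc3)c2c1O[C@H](c1ccc(OCc3ccccc3)c(OCc3ccccc3)c1)[C@@H](O)C2 | intermediate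
19 | (2R,3S)-2-(3,4-dihydroxyphenyl)-8-[(2S,4S)-2-(3,4-dihydroxyphenyl)-7-hydroxychroman-4-yl]chroman-3,5,7-triol (CNP0227165.3) | Oc1ccc2c(c1)O[C@H](c1ccc(O)c(O)c1)C[C@@H]2c1c(O)cc(O)c2c1O[C@H](c1ccc(O)c(O)c1)[C@@H](O)C2 | target

**Step count and risks**
Total step count: 8. Longest linear sequence: 6 steps (steps 1, 2, 3, 4, 7, 8).

Steps most likely to fail:

Step 7. Carbometalation may be slow at a β-carbon that carries a di-ortho-oxygenated, strongly donating aryl group, protodeboronation of the electron-rich ortho-hydroxyaryl boronate may outrun it, and facial control may erode. The fallback gives up catalyst control and sets out from chalcone 11. A Friedel–Crafts conjugate addition of free resorcinol (Sc(OTf)3, 10 mol %, MeCN/CH2Cl2, 40 °C; then PPTS, 4 Å MS) should give, after cyclodehydration, (2R,3S)-5,7-bis(benzyloxy)-2-[3,4-bis(benzyloxy)phenyl]-8-{(4S)-2-[3,4-bis(benzyloxy)phenyl]-7-hydroxy-4H-chromen-4-yl}chroman-3-ol F1 together with its (4R) epimer F2. The two are diastereomers because of the catechin unit and would be separated by preparative HPLC. F1 under the conditions of step 8 comes back to the route at target 19.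

Step 8. Saturation of the hindered enol ether may be slow or poorly face-selective, the 4H-chromene may be oxidized by air to the flavylium ion, and the benzylic C2–O bond may be opened by hydrogenolysis. The fallback separates reduction from deprotection and sets out from 18. Ionic hydrogenation (Et3SiH, CF3CO2H, CH2Cl2, −40 °C) protonates C3 and delivers hydride axially to the cyclic oxocarbenium ion, which should leave both aryl groups equatorial and cis, giving (2R,3S)-5,7-bis(benzyloxy)-8-{(2S,4S)-7-(benzyloxy)-2-[3,4-bis(benzyloxy)phenyl]chroman-4-yl}-2-[3,4-bis(benzyloxy)phenyl]chroman-3-ol F3. Hydrogenolysis of F3 (H2, Pd(OH)2/C, THF/MeOH) comes back at target 19.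

Step 3. The alkoxide-bearing aryl bromide may exchange incompletely, the dianion may be quenched by proton transfer, and the flanking benzyl ethers may be deprotonated at their benzylic positions. The fallback avoids the aryllithium and the aldehyde and sets out from bromide 5. Acetophenone 9 is α-methylenated (paraformaldehyde, diisopropylammonium trifluoroacetate, THF, reflux) to 1-[3,4-bis(benzyloxy)phenyl]prop-2-en-1-one F4. A Heck reaction of 5 with F4 (Pd2(dba)3, P(t-Bu)3·HBF4, Cs2CO3, 1,4-dioxane, 90 °C) comes back at chalcone 11.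

**Further compounds**
F1 | step 7 | (2R,3S)-5,7-bis(benzyloxy)-2-[3,4-bis(benzyloxy)phenyl]-8-{(4S)-2-[3,4-bis(benzyloxy)phenyl]-7-hydroxy-4H-chromen-4-yl}chroman-3-ol | Oc1ccc2c(c1)OC(c1ccc(OCc3ccccc3)c(OCc3ccccc3)c1)=C[C@@H]2c1c(OCc3ccccc3)cc(OCc3ccccc3)c2c1O[C@H](c1ccc(OCc3ccccc3)c(OCc3ccccc3)c1)[C@@H](O)C2
F2 | step 7 | (2R,3S)-5,7-bis(benzyloxy)-2-[3,4-bis(benzyloxy)phenyl]-8-{(4R)-2-[3,4-bis(benzyloxy)phenyl]-7-hydroxy-4H-chromen-4-yl}chroman-3-ol | Oc1ccc2c(c1)OC(c1ccc(OCc3ccccc3)c(OCc3ccccc3)c1)=C[C@H]2c1c(OCc3ccccc3)cc(OCc3ccccc3)c2c1O[C@H](c1ccc(OCc3ccccc3)c(OCc3ccccc3)c1)[C@@H](O)C2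
F3 | step 8 | (2R,3S)-5,7-bis(benzyloxy)-8-{(2S,4S)-7-(benzyloxy)-2-[3,4-bis(benzyloxy)phenyl]chroman-4-yl}-2-[3,4-bis(benzyloxy)phenyl]chroman-3-ol | O(Cc3ccccc3)c1ccc2c(c1)O[C@H](c1ccc(OCc3ccccc3)c(OCc3ccccc3)c1)C[C@@H]2c1c(OCc3ccccc3)cc(OCc3ccccc3)c2c1O[C@H](c1ccc(OCc3ccccc3)c(OCc3ccccc3)c1)[C@@H](O)C2
F4 | step 3 | 1-[3,4-bis(benzyloxy)phenyl]prop-2-en-1-one | C=CC(=O)c1ccc(OCc2ccccc2)c(OCc2ccccc2)c1
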